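(The data were computed with made-up constants; the scatter is artificial.)

Why does target crawl in the teal run after 1.25 d, with electrophile still at 36.6 % of its charge at the last reading?

| flask | electrophile | free base | protonated nucleophile | remark | time |
|---|---|---|---|---|---|
| amber | 1.1 M | 0.80 M | 1.2 M | run made earlier |  |
| teal | 1.8 M | 0.80 M | 1.2 M | run made earlier |  |
| grey | 0.80 M | 0.80 M | 2.4 M | run made earlier |  |
| flask | 0.80 M | 0.800 M | 1.20 M |  | 2.5 d |

| run | time / d | electrophile / % | target / % |
|---|---|---|---|
| amber | 0.625 | 36.0 | 20.2 |
| amber | 1.25 | 32.8 | 29.2 |
| amber | 1.67 | 30.9 | 31.1 |
| amber | 2.50 | 31.0 | 32.9 |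
| amber | 3.00 | 30.2 | 34.2 |
| teal | 0.250 | 45.0 | 10.3 |
| teal | 0.833 | 38.4 | 16.9 |
| teal | 1.25 | 36.8 | 20.7 |
| teal | 2.00 | 36.6 | 22.0 |
| teal | 3.00 | 36.6 | 23.2 |
| grey | 0.250 | 43.5 | 14.3 |
| grey | 0.833 | 32.9 | 28.5 |
| grey | 1.25 | 29.5 | 34.8 |
| grey | 2.00 | 26.4 | 40.4 |
| grey | 3.00 | 24.0 | 43.5 |

(standard deviation of a reading: 1 percentage point)

- the earlier runs were read with a standard deviation of 1 percentage point
- on the list of suspects stand: electrophile + nucleophile -> acid set free + target; nucleophile + acid set free <-> protonated nucleophile; acid set free + free base <-> salt of the base; electrophile <-> dormant form; target -> over-reaction product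
- what has gone from electrophile into another species counts as reacted, even if it can come back
- the earlier runs do not show how much of nucleophile is bound; that part of a forecast is a guess

- part of the electrophile that has reacted at 2.5 d
- share of the unused nucleophile that is free and not bound as protonated nucleophile, at 2.5 d

Is this one long time constant? It looks more like a ceiling: amber, charged with less electrophile than teal on the same free base, ends higher in percent of its charge.

What sets the ceiling? I take free base as the limiting reagent. Nucleophile is charged as protonated nucleophile, so one free base releases it, and a second takes up the acid set free: two per target. For the flask that gives 50.0 %, the target ceiling, free base charged over twice the electrophile charged, as a fraction of the electrophile charge.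

Does it fit? Amber's ceiling is 36.4 % against a last reading of 34.2 %; teal's is 22.2 % against 23.2 %, each reading with a scatter of 1 percentage point.

And grey? It has the flask's ceiling but read 43.5 % at 3.00 d, still rising. The ceiling gives the height, not the time. While free base and acid set free stand low, free nucleophile, as a fraction of the electrophile charge, is twice the gap below the ceiling, with over-reaction product counted as target. If the target step runs on free nucleophile, as the suspects have it, its rate falls as that gap closes; grey's reading before the last was 40.4 % at 2.00 d.

The forecast says 73 % reacted and 5.5 % free, reasoning that “each target consumes two base equivalents”.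

The flask gives 73.3 % and 13.5 %.

    electrophile + nucleophile → acid set free + target (k = 0.0660 M⁻¹ h⁻¹)
    nucleophile + acid set free ⇌ protonated nucleophile, settled at all times (K = 280 M⁻¹)
    acid set free + free base ⇌ salt of the base, settled at all times (K = 2600 M⁻¹)
    electrophile ⇌ dormant form (K = 1.10, k = 0.210 h⁻¹)
    target → over-reaction product (k = 0.00120 h⁻¹)

In the flask, free base fell to 8.57 % of its charge by 0.250 d while electrophile and dormant form shared out, with a relaxation half-life of 0.0720 d by that step alone, short against 2.5 d. Target then climbed on the free nucleophile to 41.2 % at 2.50 d, beside 2.16 % of over-reaction product. Twice the gap, over-reaction product counted as target, is 13.3 % of the electrophile charge, and the flask held 14.4 % as free nucleophile.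

The neighbour flask with 0.32 M of free base has a ceiling of 20.0 %. At 2.50 d that flask held target 20.3 % and over-reaction product 1.04 %, together 21.3 %, above the ceiling with 0.0720 M of acid set free standing, so the ceiling is an estimate and not a bound; 62.7 % had reacted and 4.73 % of the unused nucleophile was free.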